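**Assumption:** the SMILES is read as the (1S,3aR,4S,6aR) isomer (cis-fused 3a,6a-diol, each aryl group cis to the neighbouring bridgehead OH). O-Benzylvanillin and dimethyl succinate are bought; D-(−)-diisopropyl tartrate is a purchased reagent.

**Retrosynthetic overview**
1. The target comes from hydrogenolysis of its bis(O-benzyl) ether.
2. Both tetrahydrofuran rings and all four stereocentres come from one flask: double Sharpless epoxidation of a (2E,3E)-2,3-bis(arylidene)butane-1,4-diol, then acid-triggered double 5-endo opening of the C2-symmetric bis-epoxide. Each CH2OH attacks the benzylic carbon of the other oxirane with inversion.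
3. Ring order: the two oxiranes first, then the first tetrahydrofuran, then the second one fused onto it. The oxirane oxygens end as the two cis tertiary OH groups.
4. The diene diol comes from alane reduction of the (E,E)-bis(arylidene)succinic acid, which is made by a double Stobbe condensation of O-benzylvanillin with dimethyl succinate.

**Route**

Step 1
Reactants: 1 4-benzyloxy-3-methoxybenzaldehyde (O-benzylvanillin, 2.2 eq); 2 dimethyl succinate
Product: 3 (2E,3E)-2,3-bis[(4-benzyloxy-3-methoxyphenyl)methylidene]butanedioic acid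
Conditions: NaOMe (3 eq), THF–toluene, 0 °C → reflux; then 2 M HCl
Reagents that add atoms: none
Why: Stobbe condensation run twice in one flask (aldol addition, lactonisation onto the other ester, E1cB opening to the carboxylate) gives the diacid directly with the thermodynamically preferred E,E geometry (each aryl trans to its CO2H); no stereocentre is formed.

Step 2
Reactants: 3 (2E,3E)-2,3-bis[(4-benzyloxy-3-methoxyphenyl)methylidene]butanedioic acid
Product: 4 (2E,3E)-2,3-bis[(4-benzyloxy-3-methoxyphenyl)methylidene]butane-1,4-diol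
Conditions: LiAlH4, AlCl3 (3:1), THF, 0 °C
Reagents that add atoms: none
Why: Alane reduction; AlH3 made in the flask reduces the two carboxylic acids to CH2OH by 1,2-hydride delivery without touching the conjugated C=C bonds or the benzyl ethers, so each aryl stays trans to its CH2OH and no stereocentre is formed.

Step 3
Reactants: 4 (2E,3E)-2,3-bis[(4-benzyloxy-3-methoxyphenyl)methylidene]butane-1,4-diol
Product: 7 (1S,3aR,4S,6aR)-1,4-bis(4-benzyloxy-3-methoxyphenyl)tetrahydro-1H,3H-furo[3,4-c]furan-3a,6a-diol, via bis-epoxide 5 (not isolated), via spiro-epoxy tetrahydrofuran 6 (not isolated)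
Conditions: Ti(OiPr)4 (20 mol %), D-(−)-DIPT (26 mol %), t-BuOOH (2.4 eq, isooctane), 4 Å MS, CH2Cl2, −25 °C; then CSA (0.5 eq), −25 → 0 °C
Reagents that add atoms: tert-butyl hydroperoxide, CC(C)(C)OO
Why: Proposed new method: a double Sharpless asymmetric epoxidation under reagent control (D-(−)-tartrate makes each oxirane 2R,3R, the mirror image of the 2S,3S epoxides that L-(+)-tartrate gives with (E)-2-substituted cinnamyl alcohols; the second epoxidation raises the ee because the minor enantiomer is diverted to a meso bis-epoxide that cannot close to a cis-fused bicycle) is followed in the same flask by an acid-triggered double 5-endo epoxide opening, in which each primary OH attacks the electron-rich benzylic carbon of the other oxirane from the face anti to the leaving oxygen (the tether allows only this face, so both benzylic carbons invert from R to S) while the two oxirane oxygens stay on the quaternary carbons as the cis tertiary OH groups (both R); the closest known reaction type is the acid-catalysed 5-endo cyclisation of 4-aryl-3,4-epoxy alcohols to 2-aryl-3-hydroxytetrahydrofurans.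

Step 4
Reactants: 7 (1S,3aR,4S,6aR)-1,4-bis(4-benzyloxy-3-methoxyphenyl)tetrahydro-1H,3H-furo[3,4-c]furan-3a,6a-diol
Product: 8 (1S,3aR,4S,6aR)-1,4-bis(4-hydroxy-3-methoxyphenyl)tetrahydro-1H,3H-furo[3,4-c]furan-3a,6a-diol
Conditions: H2 (1 atm), 10 % Pd/C, EtOAc–MeOH, rt, stopped at 2 eq H2
Reagents that add atoms: none
Why: Catalytic hydrogenolysis under neutral conditions cleaves the two aryl benzyl ethers much faster than the hindered benzylic C–O bonds of the furofuran rings, and no stereocentre is touched.

**Compound list**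
1 | 4-benzyloxy-3-methoxybenzaldehyde (O-benzylvanillin) | O=Cc1ccc(OCc2ccccc2)c(OC)c1 | starting material
2 | dimethyl succinate | COC(=O)CCC(=O)OC | starting material
3 | (2E,3E)-2,3-bis[(4-benzyloxy-3-methoxyphenyl)methylidene]butanedioic acid, each aryl trans to its CO2H | OC(=O)/C(=C/c1ccc(OCc2ccccc2)c(OC)c1)C(=C/c1ccc(OCc2ccccc2)c(OC)c1)\C(O)=O | intermediate
4 | (2E,3E)-2,3-bis[(4-benzyloxy-3-methoxyphenyl)methylidene]butane-1,4-diol, each aryl trans to its CH2OH | OC/C(=C/c1ccc(OCc2ccccc2)c(OC)c1)C(=C/c1ccc(OCc2ccccc2)c(OC)c1)\CO | intermediate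
5 | [(2R,2'R,3R,3'R)-3,3'-bis(4-benzyloxy-3-methoxyphenyl)-2,2'-bioxirane-2,2'-diyl]dimethanol (C2-symmetric bis-epoxide, aryl trans to CH2OH on each oxirane) | OC[C@]1(O[C@@H]1c1ccc(OCc2ccccc2)c(OC)c1)[C@]1(CO)O[C@@H]1c1ccc(OCc2ccccc2)c(OC)c1 | intermediate (not isolated)
6 | (2R,3R,6S,7R)-2,6-bis(4-benzyloxy-3-methoxyphenyl)-7-(hydroxymethyl)-1,5-dioxaspiro[2.4]heptan-7-ol (first tetrahydrofuran closed, second oxirane still intact and spiro-fused to it) | COc1cc(ccc1OCc1ccccc1)[C@@H]1OC[C@]2(O[C@@H]2c2ccc(OCc3ccccc3)c(OC)c2)[C@@]1(O)CO | intermediate (not isolated)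
7 | (1S,3aR,4S,6aR)-1,4-bis(4-benzyloxy-3-methoxyphenyl)tetrahydro-1H,3H-furo[3,4-c]furan-3a,6a-diol | COc1cc([C@@H]2OC[C@@]3(O)[C@H](c4ccc(OCc5ccccc5)c(OC)c4)OC[C@@]23O)ccc1OCc1ccccc1 | intermediate
8 | (1S,3aR,4S,6aR)-1,4-bis(4-hydroxy-3-methoxyphenyl)tetrahydro-1H,3H-furo[3,4-c]furan-3a,6a-diol | COc1cc([C@@H]2OC[C@@]3(O)[C@H](c4ccc(O)c(OC)c4)OC[C@@]23O)ccc1O | target

**Step count and risks**
Total steps: 4. Longest linear sequence: 4 (1 + 2 → 3 → 4 → 7 → 8).

Most likely to fail, in order:

Step 3. The 1,4-diol may chelate titanium and slow the epoxidation. The mono-epoxide may cyclise before the second alkene is epoxidised. The electron-rich benzylic oxirane may open with SN1 character, eroding the inversion or leading to a Meinwald-type rearrangement. The fallback sets out from 4 and removes the free hydroxyls and the Lewis acid from the epoxidation. TBSCl and imidazole in DMF give the bis(tert-butyldimethylsilyl) ether F1. Shi epoxidation (D-fructose-derived Shi ketone, KHSO5, K2CO3, MeCN–dimethoxymethane–aqueous buffer at pH 10.5, 0 °C) delivers oxygen to the same faces as above and gives the (2R,2'R,3R,3'R) bis-epoxide bis(silyl ether) F2, which can be isolated under these basic conditions. Bu4NF in THF at 0 °C then releases bis-epoxide 5, where the fallback comes back to the route; 5 is taken through the CSA stage of step 3 to 7.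

Step 1. The second condensation competes with early opening to the mono-condensed half-ester salt, which does not condense again. The fallback sets out from 1 and 2 and goes stepwise. NaOMe in MeOH at reflux with one equivalent of 1 gives (E)-4-(4-benzyloxy-3-methoxyphenyl)-3-(methoxycarbonyl)but-3-enoic acid F3. MeI and K2CO3 in DMF give dimethyl (E)-2-(4-benzyloxy-3-methoxybenzylidene)succinate F4. A second Stobbe condensation of F4 with 1 (NaOMe, MeOH, reflux) gives the (2E,3E)-bis(arylidene)succinic acid monomethyl ester F5. Saponification (NaOH, aqueous MeOH, reflux, then HCl) comes back to the route at 3.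

Step 2. The dialuminium carboxylate may be poorly soluble and reduce incompletely, or partial conjugate reduction may occur. The fallback sets out from 3. MeI and K2CO3 in DMF give dimethyl (2E,3E)-2,3-bis(4-benzyloxy-3-methoxybenzylidene)succinate F6. i-Bu2AlH in CH2Cl2 at −78 → 0 °C reduces the two esters and comes back to the route at 4.

Step 4 is the least risky: debenzylation of furofuran lignan benzyl ethers under neutral hydrogenolysis is well precedented.

**Further compounds**
F1 | step 3 | (2E,3E)-2,3-bis[(4-benzyloxy-3-methoxyphenyl)methylidene]butane-1,4-diol bis(tert-butyldimethylsilyl) ether | CC(C)(C)[Si](C)(C)OC/C(=C/c1ccc(OCc2ccccc2)c(OC)c1)C(=C/c1ccc(OCc2ccccc2)c(OC)c1)\CO[Si](C)(C)C(C)(C)C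
F2 | step 3 | (2R,2'R,3R,3'R)-3,3'-bis(4-benzyloxy-3-methoxyphenyl)-2,2'-bis[(tert-butyldimethylsilyloxy)methyl]-2,2'-bioxirane | CC(C)(C)[Si](C)(C)OC[C@]1(O[C@@H]1c1ccc(OCc2ccccc2)c(OC)c1)[C@]1(CO[Si](C)(C)C(C)(C)C)O[C@@H]1c1ccc(OCc2ccccc2)c(OC)c1
F3 | step 1 | (E)-4-(4-benzyloxy-3-methoxyphenyl)-3-(methoxycarbonyl)but-3-enoic acid | COC(=O)/C(=C/c1ccc(OCc2ccccc2)c(OC)c1)CC(O)=O
F4 | step 1 | dimethyl (E)-2-(4-benzyloxy-3-methoxybenzylidene)succinate | COC(=O)/C(=C/c1ccc(OCc2ccccc2)c(OC)c1)CC(=O)OC
F5 | step 1 | (2E,3E)-2,3-bis(4-benzyloxy-3-methoxybenzylidene)succinic acid monomethyl ester | COC(=O)/C(=C/c1ccc(OCc2ccccc2)c(OC)c1)C(=C/c1ccc(OCc2ccccc2)c(OC)c1)\C(O)=O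
F6 | step 2 | dimethyl (2E,3E)-2,3-bis(4-benzyloxy-3-methoxybenzylidene)succinate | COC(=O)/C(=C/c1ccc(OCc2ccccc2)c(OC)c1)C(=C/c1ccc(OCc2ccccc2)c(OC)c1)\C(=O)OC
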